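**Amounts.** Your flasks charge 0.49 M of first end groups against 0.480 M of second end groups, and maple is Friday's charge read later.

| flask | first end groups | second end groups | remark | time |
|---|---|---|---|---|
| Friday's | 0.49 M | 0.48 M | run made earlier |  |
| Sunday's | 0.24 M | 0.48 M | run made earlier |  |
| Thursday's | 0.98 M | 0.48 M | run made earlier |  |
| Saturday's | 0.49 M | 0.96 M | run made earlier |  |
| maple | 0.49 M | 0.480 M | everything together in a closed stirred flask, run for 2.5 h | 2.5 h |
| ash | 0.49 M | 0.480 M | one stirred flow tank at steady state, fed with the mixture as stated, mean residence time 2.5 h |  |
| oak | 0.49 M | 0.480 M | a single well-mixed tank run continuously and read at steady state, 25.0 h in it on average |  |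
| larch | 0.49 M (fed, over 2.50 h) | 0.480 M | a stirred flask in which first end groups is dosed at a steady rate over 2.50 h without added volume, worked up at 2.5 h | 2.5 h |

| run | time / min | links / % | rings / % | first end groups / % |
|---|---|---|---|---|
| Friday's | 8.00 | 31.7 | 0.3 | 55.3 |
| Friday's | 15.0 | 42.3 | 1.0 | 40.3 |
| Friday's | 40.0 | 54.9 | 1.5 | 21.7 |
| Friday's | 90.0 | 58.7 | 2.0 | 13.1 |
| Sunday's | 8.00 | 36.2 | 0 | 57.0 |
| Sunday's | 15.0 | 50.7 | 1.0 | 40.4 |
| Sunday's | 40.0 | 69.1 | 1.9 | 18.7 |
| Sunday's | 90.0 | 75.9 | 2.2 | 9.5 |
| Thursday's | 12.0 | 29.6 | 0.6 | 42.5 |
| Thursday's | 30.0 | 36.0 | 1.3 | 25.4 |
| Thursday's | 60.0 | 37.6 | 1.8 | 16.3 |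
| Thursday's | 90.0 | 36.9 | 2.1 | 12.0 |
| Saturday's | 8.00 | 54.3 | 0.4 | 36.7 |
| Saturday's | 15.0 | 68.6 | 0.9 | 20.0 |
| Saturday's | 40.0 | 82.4 | 0.7 | 5.6 |
| Saturday's | 90.0 | 85.0 | 0.7 | 2.2 |

(each reading ± 0.3 percentage points)

- the stated concentrations are those of everything mixed, before any reaction; amounts are the same in each set-up
- the feed brings no volume worth counting
- the earlier runs were made in a closed, stirred flask

- the set-up with the highest share of links in all that became links or rings, at the outlet or at the end ("none" if the first two lie within 2 percentage points) (maple / ash / oak / larch / none)
- share of links in all that became links or rings, at the outlet or at the end, maple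
- share of links in all that became links or rings, at the outlet or at the end, ash
- share of links in all that became links or rings, at the outlet or at the end, oak
- share of links in all that became links or rings, at the outlet or at the end, larch

**Links alone.** With links as the one product, the share stands at 100%.

**Adding rings.** Friday's last reading, at 90.0 min, gives 58.7% links to 2.0% rings, a share of 96.7%. The selectivity factor, link growth over ring growth, reads as sinking, though. From 40.0 min to 90.0 min links gained 3.8 percentage points and rings 0.5 points, a ratio of 7.60 against 29.4 over the whole run, so late product reads poorer.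

**Adding decay.** Link growth per first end group still free shows how much link-making power remains, and I take that power as the level of second end groups. In Sunday's run it reads 0.0425 /min early and 0.00965 /min late, with mid-times 53.5 min apart. That gives a reading for the half-life of link-making power, the time in which this growth falls by half: 25.0 min.

Now count. Maple's 2.5 h is 6.00 half-lives and Friday's last reading 3.60, so I reckon maple a little under Friday's share. With a first-order loss of that half-life, I reckon a steady tank's level as the feed level divided by one plus τ times ln of two over the half-life, with τ the mean residence time. Ash has τ of 2.5 h, oak 25.0 h, so I reckon oak's level 8.26 times lower than ash's. Larch doses over 6.00 half-lives, so I reckon its last first end groups meet 1.56% of the starting level. I put maple first and oak last.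

**The forecast.** It names maple: maple 95.8%, ash 90.5%, oak 59%, larch 89%. For maple it says “extrapolating Friday to 150 min gives about 59.4 links and 2.6 rings”.

**The result.** Maple gives 95.7%, ash 92.1%, oak 62.6%, larch 90.9%, so maple stands first.

    first end groups + second end groups → links (k = 8.90 /M/h)
    first end groups + second end groups → rings, rate k2*[first end groups] as long as [second end groups] is above zero (k = 0.0510 /h)
    second end groups → decomposed reagent (k = 1.20 /h)
    2 first end groups → self-condensation product (k = 1.70 /M/h)

At 2.50 h maple keeps 0.160% of its second end groups, the limiting reagent, beside 0.177 M of decomposed reagent. Put the half-life 25.0 min on ash: second end groups reckon at 0.0930 M, and ash's tank stands at 0.0669 M.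

Readings and results were generated by integration for an exercise; the scatter is artificial.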